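(The runs stem from a simulated flask with constants of no real substance, noise included.)

- Target first: in these runs it fills up and then leaks away, so compare the two rates at the moment the filling ends.

| flask | starting material | enzyme | remark | time |
|---|---|---|---|---|
| noon | 0.028 M | 0.01 mol% | run made earlier |  |
| winter | 0.044 M | 0.01 mol% | run made earlier |  |
| midnight | 0.020 M | 0.015 mol% | run made earlier |  |
| flask | 0.020 M | 0.01 mol% |  | 80 min |

- noon (time / min: target / %, starting material / %): 0.500: 86.6, 11.8; 1.00: 99.1, 0; 2.00: 95.7, 0; 5.00: 89.6, 0; 10.0: 87.6, 0.5; 20.0: 82.4, 0; 50.0: 80.0, 2.0
- winter (time / min: target / %, starting material / %): 0.500: 91.1, 6.2; 1.00: 97.1, 0; 2.00: 94.3, 0.5; 5.00: 86.0, 0.9; 10.0: 85.0, 0; 20.0: 83.4, 0.2; 50.0: 76.5, 0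
- midnight (time / min: target / %, starting material / %): 0.500: 94.5, 4.7; 1.50: 97.5, 0.7; 5.00: 89.3, 1.8; 15.0: 85.8, 0; 50.0: 79.3, 0.8

(scatter of a reading: 1 percentage point)

1. time, not beyond 80 min, at which the flask holds most target
2. the amount of target, in percent of the starting material charged, at that time
3. earliest time at which at least nineteen twentieths of that best amount are there, in min
4. latest time at which they still are, in min

- what was read earlier has a scatter of 1 percentage point, one standard deviation

- Turn the question round: what would have to be true for the flask's top to stand a twentieth short of the charge?
- Read the noon run, which has the flask's loading. It shows 0 % starting material at 1.00 min, so take that as the filling time. Between 2.00 min and 5.00 min its target falls by a fraction 0.0203 /min of the charge.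
- Divide the filling rate, one charge per filling time, by that leaking rate. This gives 49.2, the fill-to-loss ratio, a kind of selectivity factor.
- Its inverse estimates the fraction of the charge leaked while filling, and so the gap below the charge at the top. A gap of a twentieth needs a ratio of 20.0, and noon reads 2.46 times that.
- Repeat this on the winter run: the leak of 0.0277 /min gives a ratio of 36.1, still above the critical value.
- My reckoning: the flask's charge is smaller than noon's, and the winter run's larger charge read a lower ratio. Take noon's ratio for the flask, which puts its top near 98.0 %.
- The forecast gives 98 % at 0.9 min, with the window from 0.63 min to 3.6 min. Its ground for the slow fall: “So the loss appears to scale with enzyme concentration, and the flask should lose target more slowly.”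

- The flask peaks at 98.0 % at 1.13 min, later than the forecast's 0.9 min, and its window runs from 0.692 min to 4.67 min, against the forecast's 3.6 min.

    2 enzyme → spent catalyst (k = 32000 /M/min)
    target + enzyme ⇌ isomer of the product + enzyme, rate k2*[enzyme]*[target] forward; the back reaction follows from the equilibrium constant (K = 0.350, k = 12000 /M/min)
    starting material + enzyme → target + enzyme, rate k3*[starting material]*[enzyme]/(1 + ([starting material]/Km3)) (7.00 mM, k = 69000 /M/s)

- At the peak the flask holds 1.77 % isomer of the product and 0.271 % starting material. Apply the ratio to the flask's own curve: target falls from 97.2 % at 1.70 min to 93.2 % at 4.53 min, which gives 63.1 and a top near 98.4 %. Put the winter ratio, read at 0.044 M, on the neighbour flask charged with 0.050 M at the same loading: it gives 97.2 %, and that neighbour flask's best is 97.4 %.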